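**Retrosynthetic overview**
- The furanone ring is formed last: after oxidation of C1 and desilylation, the C10 hydroxyl adds to C3 of a ten-membered cyclodec-4-en-2-yn-1-one (5-endo-dig).
- The strategy rests on C1: it is a carbonyl carbon bonded to fully substituted C10 and to the C2=C3–C4=C5 dienyl unit of the ten-membered carbocycle. With C2≡C3 as an alkyne, the carbocycle closes at C1–C2 by Cr(II)/Ni addition of an iodoalkyne to an aldehyde that has no α-hydrogen.
- The open-chain precursor comes from a C7–C8 chromium allylation of a citramalate-derived C8 aldehyde with a (6R)-3-(bromomethyl)butenolide; C8 is then inverted during Mitsunobu esterification with isobutyric acid.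
- The butenolide comes from butynediol: two Red-Al/I2 hydroiodinations, a Sonogashira coupling, a ligand-controlled alkynylation (C6) and a Pd/CO lactonisation.
- Ring order: butenolide (which becomes the methylene lactone), then the ten-membered carbocycle, then the furanone.

Key step: step 19

**Remarks**
- Locants C1–C15 are those of the germacrane skeleton of the target (lactone C12(=O)–O–C6, C14 = methyl on C10, C15 = CH2O on C4).
- Assumption: the chromium allylation in step 13 passes through the closed chair transition state, which gives the 7,8-anti adduct (8S); the isobutyrate is therefore introduced with inversion (step 14), not by simple acylation.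
- Assumption: (S,S)-ProPhenol is taken as the ligand antipode that delivers the alkynylzinc to the Si face of aldehyde 7; if the sense proves opposite, the other antipode is used.
- C15 is carried as a TBDPS ether and C1/C10 as an acetonide until step 15, so that the acid step does not touch C15.
- Abbreviation: SC = (1E)-2-{[(tert-butyldiphenylsilyl)oxy]methyl}-4-(trimethylsilyl)but-1-en-3-yn-1-yl (the C5=C4 unit, alkyne cis to C6); SC-I is the same group with iodine in place of SiMe3. The alkene geometry never changes; only its CIP label does.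

**Route**

Step 1
Reactants: 1 2-butyne-1,4-diol
Product: 2 4-[(tert-butyldiphenylsilyl)oxy]but-2-yn-1-ol
Conditions: NaH (1.0 equiv), THF, 0 °C to rt; then TBDPSCl (1.0 equiv)
Reagents that add atoms: tert-butyl(chloro)diphenylsilane, CC(C)(C)[Si](Cl)(c1ccccc1)c1ccccc1
Why: O-silylation of the sparingly soluble mono-sodium alkoxide of a symmetrical diol should stop at the mono-ether.

Step 2
Reactants: 2 4-[(tert-butyldiphenylsilyl)oxy]but-2-yn-1-ol
Product: 4 (Z)-4-[(tert-butyldiphenylsilyl)oxy]-3-iodobut-2-en-1-ol, via cyclic vinylalanate 3 (not isolated)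
Conditions: Red-Al (1.6 equiv), THF, 0 °C; then I2, −78 to 0 °C
Reagents that add atoms: iodine, II
Why: Alkoxide-directed trans-hydroalumination of the propargylic alcohol puts aluminium on the distal alkyne carbon in a five-membered alanate, and iodinolysis with retention gives the iodoalkene with iodine cis to CH2OH.

Step 3
Reactants: 4 (Z)-4-[(tert-butyldiphenylsilyl)oxy]-3-iodobut-2-en-1-ol; 5 trimethylsilylacetylene
Product: 6 (E)-3-{[(tert-butyldiphenylsilyl)oxy]methyl}-5-(trimethylsilyl)pent-2-en-4-yn-1-ol (alkyne cis to CH2OH)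
Conditions: PdCl2(PPh3)2 (cat.), CuI (cat.), Et3N, THF, rt
Reagents that add atoms: none
Why: Sonogashira coupling of an alkenyl iodide proceeds with retention of alkene geometry, so the alkyne (C2≡C3) ends cis to the future C6.

Step 4
Reactants: 6 (E)-3-{[(tert-butyldiphenylsilyl)oxy]methyl}-5-(trimethylsilyl)pent-2-en-4-yn-1-ol
Product: 7 (E)-3-{[(tert-butyldiphenylsilyl)oxy]methyl}-5-(trimethylsilyl)pent-2-en-4-ynal
Conditions: MnO2 (excess), CH2Cl2, rt
Reagents that add atoms: none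
Why: Neutral heterogeneous allylic oxidation with MnO2 should give the enal without isomerising the trisubstituted alkene.

Step 5
Reactants: 7 (E)-3-{[(tert-butyldiphenylsilyl)oxy]methyl}-5-(trimethylsilyl)pent-2-en-4-ynal; 8 tert-butyldimethyl(prop-2-yn-1-yloxy)silane
Product: 9 (4R,5E)-1-[(tert-butyldimethylsilyl)oxy]-6-{[(tert-butyldiphenylsilyl)oxy]methyl}-8-(trimethylsilyl)oct-5-ene-2,7-diyn-4-ol
Conditions: Me2Zn (3 equiv), 8 (3 equiv), (S,S)-ProPhenol (20 mol%), Ph3P=O (40 mol%), toluene, 0 °C; aq NH4Cl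
Reagents that add atoms: none
Why: Dinuclear zinc–ProPhenol catalysed enantioselective alkynylation of an enal; the ligand controls the face, and Si-face addition sets C6 as R.

Step 6
Reactants: 9 (4R,5E)-1-[(tert-butyldimethylsilyl)oxy]-6-{[(tert-butyldiphenylsilyl)oxy]methyl}-8-(trimethylsilyl)oct-5-ene-2,7-diyn-4-ol
Product: 11 (2Z,4R,5E)-1-[(tert-butyldimethylsilyl)oxy]-6-{[(tert-butyldiphenylsilyl)oxy]methyl}-2-iodo-8-(trimethylsilyl)octa-2,5-dien-7-yn-4-ol, via cyclic vinylalanate 10 (not isolated)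
Conditions: Red-Al, THF, −20 to 0 °C; then I2, −78 °C
Reagents that add atoms: iodine, II
Why: The C6 alkoxide directs trans-hydroalumination to the adjacent C7≡C11 alkyne only (the silylated enyne has no directing group), giving after iodinolysis the C11 iodide cis to C6, with C6 untouched.

Step 7
Reactants: 11 (2Z,4R,5E)-1-[(tert-butyldimethylsilyl)oxy]-6-{[(tert-butyldiphenylsilyl)oxy]methyl}-2-iodo-8-(trimethylsilyl)octa-2,5-dien-7-yn-4-ol
Product: 12 (5R)-3-{[(tert-butyldimethylsilyl)oxy]methyl}-5-SC-furan-2(5H)-one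
Conditions: PdCl2(PPh3)2 (5 mol%), CO (1 atm), K2CO3, THF, rt
Reagents that add atoms: carbon monoxide, [C-]#[O+]
Why: Pd-catalysed cyclocarbonylation: oxidative addition at C11–I, CO insertion and capture of the acylpalladium by the cis C6 hydroxyl close the butenolide (C12 introduced) without touching C6.

Step 8
Reactants: 12 (5R)-3-{[(tert-butyldimethylsilyl)oxy]methyl}-5-SC-furan-2(5H)-one
Product: 13 (5R)-3-(hydroxymethyl)-5-SC-furan-2(5H)-one
Conditions: PPTS (cat.), MeOH, rt
Reagents that add atoms: none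
Why: Acid-catalysed methanolysis cleaves the primary TBS ether much faster than the TBDPS ether and leaves the alkynylsilane and butenolide intact.

Step 9
Reactants: 13 (5R)-3-(hydroxymethyl)-5-SC-furan-2(5H)-one
Product: 14 (5R)-3-(bromomethyl)-5-SC-furan-2(5H)-one
Conditions: CBr4, PPh3, CH2Cl2, 0 °C
Reagents that add atoms: carbon tetrabromide, BrC(Br)(Br)Br
Why: Appel bromination converts the primary allylic alcohol to the bromide under neutral conditions, avoiding base at the acidic C6–H.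

Step 10
Reactants: 15 (R)-citramalic acid
Product: 16 (R)-2-methylbutane-1,2,4-triol
Conditions: BH3·SMe2, B(OMe)3, THF, 0 °C to rt; MeOH
Reagents that add atoms: none
Why: Borane reduces both carboxylic acids to primary alcohols and does not touch the quaternary carbinol centre (future C10).

Step 11
Reactants: 16 (R)-2-methylbutane-1,2,4-triol
Product: 17 2-[(4R)-2,2,4-trimethyl-1,3-dioxolan-4-yl]ethan-1-ol
Conditions: 2,2-dimethoxypropane, acetone, TsOH (cat.), rt
Reagents that add atoms: 2,2-dimethoxypropane, COC(C)(C)OC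
Why: Thermodynamic acetalisation favours the five-membered dioxolane on the 1,2-diol (C1/C10 oxygens) over the six-membered alternative with its axial methyl, leaving the C8 hydroxyl free.

Step 12
Reactants: 17 2-[(4R)-2,2,4-trimethyl-1,3-dioxolan-4-yl]ethan-1-ol
Product: 18 2-[(4R)-2,2,4-trimethyl-1,3-dioxolan-4-yl]acetaldehyde
Conditions: (COCl)2, DMSO, CH2Cl2, −78 °C; Et3N
Reagents that add atoms: none
Why: Swern oxidation gives the C8 aldehyde under non-acidic conditions that keep the acetonide.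

Step 13
Reactants: 14 (5R)-3-(bromomethyl)-5-SC-furan-2(5H)-one; 18 2-[(4R)-2,2,4-trimethyl-1,3-dioxolan-4-yl]acetaldehyde
Product: 19 (4R,5R)-4-{(1S)-1-hydroxy-2-[(4R)-2,2,4-trimethyl-1,3-dioxolan-4-yl]ethyl}-3-methylidene-5-SC-oxolan-2-one (6R,7R,8S,10R)
Conditions: CrCl2 (3.5 equiv), THF, 0 °C to rt; 18 (1.5 equiv)
Reagents that add atoms: none
Why: Chromium(II) Barbier (Nozaki–Hiyama) allylation: the allylchromium reacts at its γ-carbon C7 through a Zimmerman–Traxler chair on the face anti to the C6 substituent (trans lactone, 7R), and because the ring holds C6 trans to the CH2Cr carbon (E-crotyl type) the adduct should be 7,8-anti, i.e. 8S.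

Step 14
Reactants: 19 (4R,5R)-4-{(1S)-1-hydroxy-2-[(4R)-2,2,4-trimethyl-1,3-dioxolan-4-yl]ethyl}-3-methylidene-5-SC-oxolan-2-one; 20 isobutyric acid
Product: 21 (1R)-1-[(2R,3R)-4-methylidene-5-oxo-2-SC-oxolan-3-yl]-2-[(4R)-2,2,4-trimethyl-1,3-dioxolan-4-yl]ethyl 2-methylpropanoate (6R,7R,8R,10R)
Conditions: PPh3, DIAD, toluene, 0 °C to rt
Reagents that add atoms: none
Why: Mitsunobu esterification displaces the C8 alkoxyphosphonium by isobutyrate with inversion (SN2), turning the 8S alcohol into the 8R ester of the target.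

Step 15
Reactants: 21 (1R)-1-[(2R,3R)-4-methylidene-5-oxo-2-SC-oxolan-3-yl]-2-[(4R)-2,2,4-trimethyl-1,3-dioxolan-4-yl]ethyl 2-methylpropanoate
Product: 22 (1R,3R)-3,4-dihydroxy-3-methyl-1-[(2R,3R)-4-methylidene-5-oxo-2-SC-oxolan-3-yl]butyl 2-methylpropanoate
Conditions: AcOH/H2O (4:1), 40 °C
Reagents that add atoms: none
Why: Aqueous acid hydrolyses the terminal acetonide, while the TBDPS ether, alkynylsilane, isobutyrate and methylene lactone are stable to these conditions.

Step 16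
Reactants: 22 (1R,3R)-3,4-dihydroxy-3-methyl-1-[(2R,3R)-4-methylidene-5-oxo-2-SC-oxolan-3-yl]butyl 2-methylpropanoate
Product: 23 (1R,3R)-3-methyl-3,4-bis[(triethylsilyl)oxy]-1-[(2R,3R)-4-methylidene-5-oxo-2-SC-oxolan-3-yl]butyl 2-methylpropanoate
Conditions: TESOTf, 2,6-lutidine, CH2Cl2, −78 to 0 °C
Reagents that add atoms: triethylsilyl trifluoromethanesulfonate, CC[Si](CC)(CC)OS(=O)(=O)C(F)(F)F
Why: The silyl triflate with a hindered base silylates both the primary C1 and the tertiary C10 hydroxyl.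

Step 17
Reactants: 23 (1R,3R)-3-methyl-3,4-bis[(triethylsilyl)oxy]-1-[(2R,3R)-4-methylidene-5-oxo-2-SC-oxolan-3-yl]butyl 2-methylpropanoate
Product: 24 (1R,3R)-3-methyl-4-oxo-3-[(triethylsilyl)oxy]-1-[(2R,3R)-4-methylidene-5-oxo-2-SC-oxolan-3-yl]butyl 2-methylpropanoate
Conditions: (COCl)2, DMSO, CH2Cl2, −78 to −40 °C; Et3N, −78 °C to rt
Reagents that add atoms: none
Why: Under Swern conditions the chlorosulfonium reagent cleaves only the primary O–SiEt3 bond and the resulting alkoxysulfonium collapses to the C1 aldehyde, leaving the tertiary TES and the TBDPS ether.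

Step 18
Reactants: 24 (1R,3R)-3-methyl-4-oxo-3-[(triethylsilyl)oxy]-1-[(2R,3R)-4-methylidene-5-oxo-2-SC-oxolan-3-yl]butyl 2-methylpropanoate
Product: 25 (1R,3R)-3-methyl-4-oxo-3-[(triethylsilyl)oxy]-1-[(2R,3R)-4-methylidene-5-oxo-2-(SC-I)-oxolan-3-yl]butyl 2-methylpropanoate (iodoalkynyl aldehyde)
Conditions: NIS, AgNO3 (10 mol%), acetone, rt, dark
Reagents that add atoms: N-iodosuccinimide, O=C1CCC(=O)N1I
Why: Silver-catalysed iododesilylation converts the alkynylsilane via a silver acetylide directly into the C2 iodoalkyne without affecting the aldehyde, which cannot enolise.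

Step 19
Reactants: 25 (1R,3R)-3-methyl-4-oxo-3-[(triethylsilyl)oxy]-1-[(2R,3R)-4-methylidene-5-oxo-2-(SC-I)-oxolan-3-yl]butyl 2-methylpropanoate
Product: 26 (6R,7R,8R,10R)-15-[(tert-butyldiphenylsilyl)oxy]-1-hydroxy-8-(isobutyryloxy)-10-[(triethylsilyl)oxy]germacra-4,11(13)-dien-2-yn-6,12-olide (ten-membered cyclic enyne carbinol; both C1 epimers expected, (1R) drawn)
Conditions: CrCl2 (8 equiv), NiCl2 (2 mol%), THF, rt, 25 added by syringe pump to 2 mM
Reagents that add atoms: none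
Why: Ni(0), formed from NiCl2 by Cr(II), inserts into the C2–I bond, and transmetalation gives an alkynylchromium(III) that adds to the C1 aldehyde, forming C1–C2 (Nozaki–Hiyama–Kishi alkynylation). The closest known reaction type is the Cr/Ni closure of iodoalkynyl aldehydes to ten-membered cyclic enediynes and enynes. The carbocycle closes in a 10-exo-trig mode, with the carbonyl oxygen outside the ring. The new C1 carbinol centre is not controlled and need not be, since both epimers give the same ynone in step 20. The selectivity required is ring closure over oligomerisation and alkyne homocoupling; it rests on slow addition at high dilution, on the turn imposed by the C4=C5 alkene (C3 cis to C6) and the trans lactone, and on the fully substituted C10. Chemoselectivity follows from the unhindered aldehyde without α-hydrogen and from the tolerance of organochromium(III) species for the esters, the methylene lactone and the silyl ethers.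

Step 20
Reactants: 26 (6R,7R,8R,10R)-15-[(tert-butyldiphenylsilyl)oxy]-1-hydroxy-8-(isobutyryloxy)-10-[(triethylsilyl)oxy]germacra-4,11(13)-dien-2-yn-6,12-olide
Product: 27 (6R,7R,8R,10R)-15-[(tert-butyldiphenylsilyl)oxy]-8-(isobutyryloxy)-1-oxo-10-[(triethylsilyl)oxy]germacra-4,11(13)-dien-2-yn-6,12-olide
Conditions: Dess–Martin periodinane, NaHCO3, CH2Cl2, 0 °C to rt
Reagents that add atoms: none
Why: Dess–Martin oxidation of the propargylic carbinol under buffered conditions converts both C1 epimers into the single conjugated ynone.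

Step 21
Reactants: 27 (6R,7R,8R,10R)-15-[(tert-butyldiphenylsilyl)oxy]-8-(isobutyryloxy)-1-oxo-10-[(triethylsilyl)oxy]germacra-4,11(13)-dien-2-yn-6,12-olide
Product: 30 (6R,7R,8R,10R)-3,10-epoxy-15-hydroxy-8-(isobutyryloxy)-1-oxogermacra-2,4,11(13)-trien-6,12-olide (target CNP0176924.3), via 10-hydroxy ynone 28 (not isolated), via furanone 15-O-TBDPS ether 29 (not isolated)
Conditions: HF·pyridine, pyridine, THF, 0 °C to rt
Reagents that add atoms: none
Why: Fluoride first frees the C10 hydroxyl, which adds to C3 of the ynone (5-endo-dig oxa-Michael addition of an α'-hydroxy ynone) to give the 3(2H)-furanone, and longer exposure removes the primary TBDPS group; the 10R configuration from citramalate is retained.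

**Compound list**

1 | 2-butyne-1,4-diol | OCC#CCO | starting material
2 | 4-[(tert-butyldiphenylsilyl)oxy]but-2-yn-1-ol | OCC#CCO[Si](c1ccccc1)(c1ccccc1)C(C)(C)C | intermediate
3 | sodium bis(2-methoxyethoxy) cyclic vinylalanate of 2 (2,5-dihydro-1,2-oxaluminol-2-uide, Al on the carbon bearing CH2OTBDPS) | [Na+].COCCO[Al-]1(OCCOC)OCC=C1CO[Si](c2ccccc2)(c2ccccc2)C(C)(C)C | intermediate (not isolated)
4 | (Z)-4-[(tert-butyldiphenylsilyl)oxy]-3-iodobut-2-en-1-ol | OC/C=C(I)/CO[Si](c1ccccc1)(c1ccccc1)C(C)(C)C | intermediate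
5 | trimethylsilylacetylene | C#C[Si](C)(C)C | starting material
6 | (E)-3-{[(tert-butyldiphenylsilyl)oxy]methyl}-5-(trimethylsilyl)pent-2-en-4-yn-1-ol | OC/C=C(/CO[Si](c1ccccc1)(c1ccccc1)C(C)(C)C)C#C[Si](C)(C)C | intermediate
7 | (E)-3-{[(tert-butyldiphenylsilyl)oxy]methyl}-5-(trimethylsilyl)pent-2-en-4-ynal | O=C/C=C(/CO[Si](c1ccccc1)(c1ccccc1)C(C)(C)C)C#C[Si](C)(C)C | intermediate
8 | tert-butyldimethyl(prop-2-yn-1-yloxy)silane | C#CCO[Si](C)(C)C(C)(C)C | starting material
9 | (4R,5E)-1-[(tert-butyldimethylsilyl)oxy]-6-{[(tert-butyldiphenylsilyl)oxy]methyl}-8-(trimethylsilyl)oct-5-ene-2,7-diyn-4-ol | CC(C)(C)[Si](C)(C)OCC#C[C@H](O)/C=C(/CO[Si](c1ccccc1)(c1ccccc1)C(C)(C)C)C#C[Si](C)(C)C | intermediate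
10 | sodium bis(2-methoxyethoxy) cyclic vinylalanate of 9 (Al on C11, O from C6) | [Na+].COCCO[Al-]1(OCCOC)O[C@H](/C=C(/CO[Si](c2ccccc2)(c2ccccc2)C(C)(C)C)C#C[Si](C)(C)C)C=C1CO[Si](C)(C)C(C)(C)C | intermediate (not isolated)
11 | (2Z,4R,5E)-1-[(tert-butyldimethylsilyl)oxy]-6-{[(tert-butyldiphenylsilyl)oxy]methyl}-2-iodo-8-(trimethylsilyl)octa-2,5-dien-7-yn-4-ol | CC(C)(C)[Si](C)(C)OC/C(I)=C/[C@H](O)/C=C(/CO[Si](c1ccccc1)(c1ccccc1)C(C)(C)C)C#C[Si](C)(C)C | intermediate
12 | (5R)-3-{[(tert-butyldimethylsilyl)oxy]methyl}-5-SC-furan-2(5H)-one | CC(C)(C)[Si](C)(C)OCC1=C[C@@H](/C=C(/CO[Si](c2ccccc2)(c2ccccc2)C(C)(C)C)C#C[Si](C)(C)C)OC1=O | intermediate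
13 | (5R)-3-(hydroxymethyl)-5-SC-furan-2(5H)-one | OCC1=C[C@@H](/C=C(/CO[Si](c2ccccc2)(c2ccccc2)C(C)(C)C)C#C[Si](C)(C)C)OC1=O | intermediate
14 | (5R)-3-(bromomethyl)-5-SC-furan-2(5H)-one | BrCC1=C[C@@H](/C=C(/CO[Si](c2ccccc2)(c2ccccc2)C(C)(C)C)C#C[Si](C)(C)C)OC1=O | intermediate
15 | (R)-citramalic acid | OC(=O)[C@@](C)(CC(=O)O)O | starting material
16 | (R)-2-methylbutane-1,2,4-triol | OC[C@@](C)(CCO)O | intermediate
17 | 2-[(4R)-2,2,4-trimethyl-1,3-dioxolan-4-yl]ethan-1-ol | OCC[C@]1(C)COC(C)(C)O1 | intermediate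
18 | 2-[(4R)-2,2,4-trimethyl-1,3-dioxolan-4-yl]acetaldehyde | O=CC[C@]1(C)COC(C)(C)O1 | intermediate
19 | (4R,5R)-4-{(1S)-1-hydroxy-2-[(4R)-2,2,4-trimethyl-1,3-dioxolan-4-yl]ethyl}-3-methylidene-5-SC-oxolan-2-one | CC1(C)OC[C@@](C)(C[C@H](O)[C@@H]2[C@@H](/C=C(/CO[Si](c3ccccc3)(c3ccccc3)C(C)(C)C)C#C[Si](C)(C)C)OC(=O)C2=C)O1 | intermediate
20 | isobutyric acid (2-methylpropanoic acid) | CC(C)C(=O)O | starting material
21 | (1R)-1-[(2R,3R)-4-methylidene-5-oxo-2-SC-oxolan-3-yl]-2-[(4R)-2,2,4-trimethyl-1,3-dioxolan-4-yl]ethyl 2-methylpropanoate | CC1(C)OC[C@@](C)(C[C@@H](OC(=O)C(C)C)[C@@H]2[C@@H](/C=C(/CO[Si](c3ccccc3)(c3ccccc3)C(C)(C)C)C#C[Si](C)(C)C)OC(=O)C2=C)O1 | intermediate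
22 | (1R,3R)-3,4-dihydroxy-3-methyl-1-[(2R,3R)-4-methylidene-5-oxo-2-SC-oxolan-3-yl]butyl 2-methylpropanoate | OC[C@@](C)(C[C@@H](OC(=O)C(C)C)[C@@H]1[C@@H](/C=C(/CO[Si](c2ccccc2)(c2ccccc2)C(C)(C)C)C#C[Si](C)(C)C)OC(=O)C1=C)O | intermediate
23 | (1R,3R)-3-methyl-3,4-bis[(triethylsilyl)oxy]-1-[(2R,3R)-4-methylidene-5-oxo-2-SC-oxolan-3-yl]butyl 2-methylpropanoate | CC[Si](CC)(CC)OC[C@@](C)(C[C@@H](OC(=O)C(C)C)[C@@H]1[C@@H](/C=C(/CO[Si](c2ccccc2)(c2ccccc2)C(C)(C)C)C#C[Si](C)(C)C)OC(=O)C1=C)O[Si](CC)(CC)CC | intermediate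
24 | (1R,3R)-3-methyl-4-oxo-3-[(triethylsilyl)oxy]-1-[(2R,3R)-4-methylidene-5-oxo-2-SC-oxolan-3-yl]butyl 2-methylpropanoate | O=C[C@@](C)(C[C@@H](OC(=O)C(C)C)[C@@H]1[C@@H](/C=C(/CO[Si](c2ccccc2)(c2ccccc2)C(C)(C)C)C#C[Si](C)(C)C)OC(=O)C1=C)O[Si](CC)(CC)CC | intermediate
25 | iodoalkynyl aldehyde (10-O-TES, 15-O-TBDPS): (1R,3R)-3-methyl-4-oxo-3-[(triethylsilyl)oxy]-1-[(2R,3R)-4-methylidene-5-oxo-2-(SC-I)-oxolan-3-yl]butyl 2-methylpropanoate | O=C[C@@](C)(C[C@@H](OC(=O)C(C)C)[C@@H]1[C@@H](/C=C(/CO[Si](c2ccccc2)(c2ccccc2)C(C)(C)C)C#CI)OC(=O)C1=C)O[Si](CC)(CC)CC | intermediate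
26 | ten-membered cyclic enyne carbinol: (6R,7R,8R,10R)-15-[(tert-butyldiphenylsilyl)oxy]-1-hydroxy-8-(isobutyryloxy)-10-[(triethylsilyl)oxy]germacra-4,11(13)-dien-2-yn-6,12-olide ((1R)-epimer drawn; the (1S)-epimer is carried along) | C=C1C(=O)O[C@@H]2/C=C(/CO[Si](c3ccccc3)(c3ccccc3)C(C)(C)C)C#C[C@@H](O)[C@@](C)(C[C@@H](OC(=O)C(C)C)[C@@H]12)O[Si](CC)(CC)CC | intermediate
27 | (6R,7R,8R,10R)-15-[(tert-butyldiphenylsilyl)oxy]-8-(isobutyryloxy)-1-oxo-10-[(triethylsilyl)oxy]germacra-4,11(13)-dien-2-yn-6,12-olide | C=C1C(=O)O[C@@H]2/C=C(/CO[Si](c3ccccc3)(c3ccccc3)C(C)(C)C)C#CC(=O)[C@@](C)(C[C@@H](OC(=O)C(C)C)[C@@H]12)O[Si](CC)(CC)CC | intermediate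
28 | (6R,7R,8R,10R)-15-[(tert-butyldiphenylsilyl)oxy]-10-hydroxy-8-(isobutyryloxy)-1-oxogermacra-4,11(13)-dien-2-yn-6,12-olide | C=C1C(=O)O[C@@H]2/C=C(/CO[Si](c3ccccc3)(c3ccccc3)C(C)(C)C)C#CC(=O)[C@@](C)(C[C@@H](OC(=O)C(C)C)[C@@H]12)O | intermediate (not isolated)
29 | (6R,7R,8R,10R)-15-[(tert-butyldiphenylsilyl)oxy]-3,10-epoxy-8-(isobutyryloxy)-1-oxogermacra-2,4,11(13)-trien-6,12-olide | C=C1C(=O)O[C@@H]2/C=C(/CO[Si](c4ccccc4)(c4ccccc4)C(C)(C)C)C3=CC(=O)[C@@](C)(C[C@@H](OC(=O)C(C)C)[C@@H]12)O3 | intermediate (not isolated)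
30 | (6R,7R,8R,10R)-3,10-epoxy-15-hydroxy-8-(isobutyryloxy)-1-oxogermacra-2,4,11(13)-trien-6,12-olide (CNP0176924.3) | C=C1C(=O)O[C@@H]2/C=C(/CO)C3=CC(=O)[C@@](C)(C[C@@H](OC(=O)C(C)C)[C@@H]12)O3 | target

**Step count**
- Total: 21 steps.
- Longest linear sequence: 18 steps (steps 1–9 and 13–21); the citramalate branch is 3 steps (10–12).

**Steps most likely to fail**

1. Step 19 (Cr/Ni macrocyclisation). Intermolecular addition (oligomers), nickel-mediated alkyne homocoupling and reduction of the C2–I bond to the terminal alkyne may outrun closure of the strained cyclodecenyne. The fallback sets out from 24. Catalytic AgOTf in CH2Cl2/MeOH/H2O should remove the alkynylsilane to give the terminal alkynyl aldehyde F1. F1 is added slowly to LiN(SiMe3)2/CeCl3 in THF at −78 °C at high dilution, so that the cerium acetylide adds to the C1 aldehyde; the route is rejoined at 26.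

2. Step 14 (Mitsunobu esterification). Displacement at the hindered C8 oxyphosphonium may be slow, allowing elimination towards C7=C8, acylation of the hydrazide, or phosphine addition to the methylene lactone. The fallback sets out from 19. Dess–Martin oxidation gives the C8 ketone F2. Reduction with (S)-Me-CBS and catecholborane at −78 °C, with the branched C7 side as the large group, should give the (8R)-alcohol F3. Acylation with isobutyryl chloride, pyridine and DMAP rejoins the route at 21.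

3. Step 13 (chromium allylation). Simple diastereoselectivity at C8 may erode, the chromium alkoxide may transfer the lactone to O8, or the bromide may lose configuration at its acidic C6–H. The fallback sets out from 14. Base-free Pd-catalysed borylation with B2pin2 gives the allylboronate F4. Thermal or Sc(OTf)3-catalysed allylboration of 18 through the tighter boron chair (same anti, trans sense), followed by aqueous work-up, rejoins the route at 19.

**Further compounds**
F1 | step 19 | (1R,3R)-3-methyl-4-oxo-3-[(triethylsilyl)oxy]-1-[(2R,3R)-4-methylidene-5-oxo-2-[(1E)-2-{[(tert-butyldiphenylsilyl)oxy]methyl}but-1-en-3-yn-1-yl]oxolan-3-yl]butyl 2-methylpropanoate (terminal alkynyl aldehyde) | O=C[C@@](C)(C[C@@H](OC(=O)C(C)C)[C@@H]1[C@@H](/C=C(/CO[Si](c2ccccc2)(c2ccccc2)C(C)(C)C)C#C)OC(=O)C1=C)O[Si](CC)(CC)CC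
F2 | step 14 | C8 ketone of 19 (C6, C7 and C10 unchanged): 3-methylidene-4-{[(4R)-2,2,4-trimethyl-1,3-dioxolan-4-yl]acetyl}-5-SC-oxolan-2-one | CC1(C)OC[C@@](C)(CC(=O)[C@@H]2[C@@H](/C=C(/CO[Si](c3ccccc3)(c3ccccc3)C(C)(C)C)C#C[Si](C)(C)C)OC(=O)C2=C)O1
F3 | step 14 | (4R,5R)-4-{(1R)-1-hydroxy-2-[(4R)-2,2,4-trimethyl-1,3-dioxolan-4-yl]ethyl}-3-methylidene-5-SC-oxolan-2-one (C8 epimer of 19) | CC1(C)OC[C@@](C)(C[C@@H](O)[C@@H]2[C@@H](/C=C(/CO[Si](c3ccccc3)(c3ccccc3)C(C)(C)C)C#C[Si](C)(C)C)OC(=O)C2=C)O1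
F4 | step 13 | (5R)-3-[(4,4,5,5-tetramethyl-1,3,2-dioxaborolan-2-yl)methyl]-5-SC-furan-2(5H)-one | CC1(C)OB(CC2=C[C@@H](/C=C(/CO[Si](c3ccccc3)(c3ccccc3)C(C)(C)C)C#C[Si](C)(C)C)OC2=O)OC1(C)C
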